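**Plan**
1. Retrosynthetic cuts, in order: C‑10'–C‑11' (sp2–sp2 Suzuki coupling, last step), C‑11'=C‑12' (boryl olefination), C‑11=C‑12 (Wittig reaction on the C10 dialdehyde), the palmitate C–O bond, C‑6–C‑7 (enol triflate coupling), C‑9'–CH3 with C‑10'–I (methylalumination), then in the ε‑ring C‑6'–C‑7' (conjugate addition) and the inserted ring carbon C‑4'.
2. Forward, ε‑half: a cyclopentenone takes up the side chain by conjugate addition with enolate silylation, is cyclopropanated, and is then enlarged oxidatively by one carbon to the cyclohexenone; reduction, C‑desilylation and methylalumination/iodination give a dienyl iodide.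
3. Forward, β‑half: (4R,6R)‑actinol is converted by enol triflate coupling, phosphonium salt formation, palmitoylation, Wittig reaction with the C10 dialdehyde and boryl olefination into a C26 polyenylboronate; the two halves are joined last.
4. Enabling feature: ring atoms C‑3'(O)–C‑4'H=C‑5'(CH3) of the ε‑ring are a 3‑methylcyclohex‑2‑en‑1‑ol, the retron of a one‑carbon‑enlarged 2‑methylcyclopentanone with C‑4' as the added atom; quaternary C‑1' allows only one enolisation and one elimination, so the double bond is fixed out of conjugation with the polyene.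
5. Stereochemistry: C‑6' from the chiral copper catalyst in the conjugate addition, C‑3' from substrate‑controlled hydride delivery syn to the side chain, C‑3 from actinol; chain geometry from stereospecific hydro‑/carbometalation, cross‑coupling and olefination.

Key step: step 5

Remark on the chemistry: the antipode of the phosphoramidite ligand in step 3 is taken to be the one that delivers the alkenyl group to the enone face giving the (R) centre; carotenoid numbering is used for ring and chain atoms.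

**Step 1**
Reactants: 1 2,4,4-trimethylcyclopentan-1-one
Product: 2 2,4,4-trimethylcyclopent-2-en-1-one
Conditions: IBX (2.0 equiv), DMSO/fluorobenzene (1:2), 75 °C
Reagents that add atoms: none
Why: IBX α,β‑dehydrogenation of a ketone through its enol–iodine adduct; only the C‑2/C‑3 bond can be desaturated because C‑4 is quaternary, and the endocyclic conjugated enone is the expected isomer.

**Step 2**
Reactants: 3 1,4-bis(trimethylsilyl)buta-1,3-diyne
Product: 5 buta-1,3-diyn-1-yl(trimethyl)silane, via lithium silylbutadiynide 4 (not isolated)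
Conditions: MeLi·LiBr (1.0 equiv), Et2O, rt; then H2O, 0 °C; kept as a dried CH2Cl2 solution
Reagents that add atoms: none
Why: Selective mono‑desilylation of a bis(silyl)diyne by Si‑to‑Li exchange with one equivalent of methyllithium, followed by protonation of the lithium acetylide.

**Step 3**
Reactants: 5 buta-1,3-diyn-1-yl(trimethyl)silane; 2 2,4,4-trimethylcyclopent-2-en-1-one
Product: 7 trimethyl({(3R)-2,4,4-trimethyl-3-[(1E)-4-(trimethylsilyl)but-1-en-3-yn-1-yl]cyclopent-1-en-1-yl}oxy)silane, via alkenylzirconocene chloride 6 (not isolated)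
Conditions: Cp2Zr(H)Cl (1.0 equiv per 5), CH2Cl2, rt; then 2, CuCl (10 mol %), AgNTf2 (11 mol %), BINOL‑derived phosphoramidite bearing a bis(1‑phenylethyl)amino group (12 mol %), TMSCl (3 equiv), Et2O, 0 °C → rt; Et3N/pentane, non‑aqueous work‑up
Reagents that add atoms: chlorotrimethylsilane, C[Si](C)(C)Cl
Why: Schwartz hydrozirconation (syn, Zr at the terminal carbon, E alkenyl metal; the silylated triple bond is slower) and copper‑catalysed asymmetric conjugate addition of the alkenylzirconocene to the cyclic enone with in situ silylation, which fixes the enol ether on the methyl‑bearing side; the new stereocentre (later C‑6') should be set by enantioface control of the chiral phosphoramidite–copper catalyst.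

**Step 4**
Reactants: 7 trimethyl({(3R)-2,4,4-trimethyl-3-[(1E)-4-(trimethylsilyl)but-1-en-3-yn-1-yl]cyclopent-1-en-1-yl}oxy)silane
Product: 8 (2R)-1,3,3-trimethyl-2-[(1E)-4-(trimethylsilyl)but-1-en-3-yn-1-yl]-5-[(trimethylsilyl)oxy]bicyclo[3.1.0]hexane (cyclopropane CH2 anti to the alkenyl group)
Conditions: Et2Zn (1.5 equiv), CH2I2 (1.5 equiv), CH2Cl2, 0 °C → rt; pyridine quench
Reagents that add atoms: diiodomethane, ICI
Why: Simmons–Smith cyclopropanation (Furukawa modification); the electron‑rich tetrasubstituted silyl enol ether should react far faster with the electrophilic zinc carbenoid than the alkyne‑conjugated alkene, and the methylene should add anti to the alkenyl group (both bridgehead centres are erased in step 5, so this ratio does not matter).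

**Step 5**
Reactants: 8 (2R)-1,3,3-trimethyl-2-[(1E)-4-(trimethylsilyl)but-1-en-3-yn-1-yl]-5-[(trimethylsilyl)oxy]bicyclo[3.1.0]hexane
Product: 10 (4R)-3,5,5-trimethyl-4-[(1E)-4-(trimethylsilyl)but-1-en-3-yn-1-yl]cyclohex-2-en-1-one, via β-chloroketone 9 (not isolated)
Conditions: FeCl3 (2.5 equiv), DMF, 0 °C → rt; then NaOAc (5 equiv), MeOH, reflux
Reagents that add atoms: none
Why: FeCl3 (trivalent iron) exchanges with the silyl ether to an iron cyclopropoxide, inner‑sphere one‑electron transfer gives the cyclopropyloxy radical, and β‑scission of the bond shared by the three‑ and five‑membered rings (C‑3'–C‑5') forms the C‑3' carbonyl and a tertiary radical at C‑5' in a ring that is now six‑membered, which takes chlorine from a second FeCl3; NaOAc then removes HCl by an E1cB path through the C‑4' enolate. The closest known reaction type is exactly this FeCl3‑mediated one‑carbon enlargement of 1‑siloxybicyclo[n.1.0]alkanes to cycloalk‑2‑enones. No ring is closed by cyclisation: the six‑membered ring arises by cleavage of the zero‑atom bridge of the bicyclo[3.1.0]hexane, so the former cyclopropane methylene becomes ring atom C‑4'. No new stereocentre is formed; the two bridgehead centres are erased and the C‑6' centre, which is not part of the breaking bond, should be carried over unchanged. The step needs scission of the internal and not the external cyclopropane bond (secured by the tertiary, methyl‑substituted radical and strain release), chlorine transfer faster than addition of the homoallylic C‑5' radical to the side‑chain alkene, and one alkene position only (secured because C‑4' alone can be deprotonated towards the chloride, while quaternary C‑1' and the weak base leave C‑6' untouched).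

**Step 6**
Reactants: 10 (4R)-3,5,5-trimethyl-4-[(1E)-4-(trimethylsilyl)but-1-en-3-yn-1-yl]cyclohex-2-en-1-one
Product: 11 (1R,4R)-3,5,5-trimethyl-4-[(1E)-4-(trimethylsilyl)but-1-en-3-yn-1-yl]cyclohex-2-en-1-ol
Conditions: LiBH(s-Bu)3 (1.2 equiv), THF, −78 °C; H2O work‑up
Reagents that add atoms: none
Why: 1,2‑Reduction of a β,β‑disubstituted cyclohexenone by a bulky trialkylborohydride; with the alkenyl group pseudo‑axial (avoiding allylic strain with the vinylic methyl) the axial methyl of the gem‑dimethyl group shields the opposite face, so hydride should arrive syn to the side chain and give the 1,4‑trans alcohol, (R) at the carbinol carbon (substrate control).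

**Step 7**
Reactants: 11 (1R,4R)-3,5,5-trimethyl-4-[(1E)-4-(trimethylsilyl)but-1-en-3-yn-1-yl]cyclohex-2-en-1-ol
Product: 12 (1R,4R)-4-[(1E)-but-1-en-3-yn-1-yl]-3,5,5-trimethylcyclohex-2-en-1-ol
Conditions: K2CO3 (0.2 equiv), MeOH, rt
Reagents that add atoms: none
Why: Base‑catalysed methanolysis of the alkynyl C–Si bond (protodesilylation); the allylic alcohol and both stereocentres are not touched.

**Step 8**
Reactants: 12 (1R,4R)-4-[(1E)-but-1-en-3-yn-1-yl]-3,5,5-trimethylcyclohex-2-en-1-ol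
Product: 14 (1R,4R)-4-[(1E,3E)-4-iodo-3-methylbuta-1,3-dien-1-yl]-3,5,5-trimethylcyclohex-2-en-1-ol, via dienylalane alkoxide 13 (not isolated)
Conditions: AlMe3 (3.0 equiv), Cp2ZrCl2 (0.3 equiv), CH2Cl2, 0 °C → rt; then I2 (1.3 equiv), THF, −30 → 0 °C; aq. potassium sodium tartrate
Reagents that add atoms: trimethylaluminium, C[Al](C)C; iodine, II
Why: Negishi zirconium‑catalysed methylalumination of the terminal alkyne (syn addition, methyl to the internal carbon C‑9') followed by iodinolysis of the alkenyl–Al bond with retention should give the (E)‑2‑methyl‑1‑iodoalkene; the hydroxyl is carried as its aluminium alkoxide.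

**Step 9**
Reactants: 15 (4R,6R)-4-hydroxy-2,2,6-trimethylcyclohexan-1-one
Product: 16 (4R,6R)-4-[(tert-butyldimethylsilyl)oxy]-2,2,6-trimethylcyclohexan-1-one
Conditions: TBSCl (1.2 equiv), imidazole (2.5 equiv), DMF, rt
Reagents that add atoms: tert-butyldimethylsilyl chloride, CC(C)(C)[Si](C)(C)Cl
Why: Silylation of a secondary alcohol under imidazole catalysis; no stereocentre is involved.

**Step 10**
Reactants: 16 (4R,6R)-4-[(tert-butyldimethylsilyl)oxy]-2,2,6-trimethylcyclohexan-1-one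
Product: 18 (4R)-4-[(tert-butyldimethylsilyl)oxy]-2,6,6-trimethylcyclohex-1-en-1-yl trifluoromethanesulfonate, via lithium enolate 17 (not isolated)
Conditions: LiN(i-Pr)2 (1.1 equiv), THF, −78 → 0 °C; then PhNTf2 (1.1 equiv), −78 °C → rt
Reagents that add atoms: N-phenylbis(trifluoromethanesulfonimide), O=S(=O)(N(c1ccccc1)S(=O)(=O)C(F)(F)F)C(F)(F)F
Why: Regiodefined enolate formation (only C‑6 carries an α‑hydrogen) and O‑triflation; the C‑6 stereocentre is erased on purpose and the carbinol centre is not touched.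

**Step 11**
Reactants: 19 (2E)-3-methylpent-2-en-4-yn-1-ol
Product: 21 (2E,4E)-3-methyl-5-(4,4,5,5-tetramethyl-1,3,2-dioxaborolan-2-yl)penta-2,4-dien-1-ol, via O-borylated dienylboronate 20 (not isolated)
Conditions: pinacolborane (2.3 equiv), Cp2Zr(H)Cl (10 mol %), Et3N (10 mol %), CH2Cl2, rt → 40 °C; aq. NH4Cl work‑up
Reagents that add atoms: pinacolborane, [H]B1OC(C)(C)C(C)(C)O1
Why: Zirconocene‑catalysed syn hydroboration of a terminal alkyne (boron at the terminal carbon, E alkene); the hydroxyl is borylated by the first equivalent and released again on aqueous work‑up.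

**Step 12**
Reactants: 18 (4R)-4-[(tert-butyldimethylsilyl)oxy]-2,6,6-trimethylcyclohex-1-en-1-yl trifluoromethanesulfonate; 21 (2E,4E)-3-methyl-5-(4,4,5,5-tetramethyl-1,3,2-dioxaborolan-2-yl)penta-2,4-dien-1-ol
Product: 22 (2E,4E)-5-{(4R)-4-[(tert-butyldimethylsilyl)oxy]-2,6,6-trimethylcyclohex-1-en-1-yl}-3-methylpenta-2,4-dien-1-ol
Conditions: Pd(PPh3)4 (10 mol %), 10% aq. TlOH (3 equiv), THF, rt, dark
Reagents that add atoms: none
Why: Suzuki–Miyaura coupling of a hindered cyclohexenyl triflate with an alkenylboronate, accelerated by TlOH; both alkene geometries should be retained.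

**Step 13**
Reactants: 22 (2E,4E)-5-{(4R)-4-[(tert-butyldimethylsilyl)oxy]-2,6,6-trimethylcyclohex-1-en-1-yl}-3-methylpenta-2,4-dien-1-ol
Product: 24 [(2E,4E)-5-[(4R)-4-hydroxy-2,6,6-trimethylcyclohex-1-en-1-yl]-3-methylpenta-2,4-dien-1-yl](triphenyl)phosphonium bromide, via silylated phosphonium bromide 23 (not isolated)
Conditions: PPh3·HBr (1.1 equiv), MeOH, rt; then 48% aq. HBr (0.1 equiv), rt; crystallisation
Reagents that add atoms: triphenylphosphine hydrobromide, Br.c1ccc(cc1)P(c1ccccc1)c1ccccc1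
Why: Acid‑mediated conversion of the dienylic alcohol into the allylic phosphonium salt (ionisation to the delocalised cation, capture by PPh3 at the terminus), after which the acidic methanol should cleave the silyl ether.

**Step 14**
Reactants: 24 [(2E,4E)-5-[(4R)-4-hydroxy-2,6,6-trimethylcyclohex-1-en-1-yl]-3-methylpenta-2,4-dien-1-yl](triphenyl)phosphonium bromide; 25 hexadecanoyl chloride
Product: 26 [(2E,4E)-5-[(4R)-4-(hexadecanoyloxy)-2,6,6-trimethylcyclohex-1-en-1-yl]-3-methylpenta-2,4-dien-1-yl](triphenyl)phosphonium bromide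
Conditions: pyridine (3 equiv), DMAP (5 mol %), CH2Cl2, 0 °C → rt
Reagents that add atoms: none
Why: DMAP‑catalysed acylation of the secondary alcohol by an acid chloride; the carbinol configuration is kept because the C–O bond is not touched.

**Step 15**
Reactants: 26 [(2E,4E)-5-[(4R)-4-(hexadecanoyloxy)-2,6,6-trimethylcyclohex-1-en-1-yl]-3-methylpenta-2,4-dien-1-yl](triphenyl)phosphonium bromide; 27 (2E,4E,6E)-2,7-dimethylocta-2,4,6-trienedial
Product: 29 (1R)-3,5,5-trimethyl-4-[(1E,3E,5E,7E,9E,11E)-3,7,12-trimethyl-13-oxotrideca-1,3,5,7,9,11-hexaen-1-yl]cyclohex-3-en-1-yl hexadecanoate, via phosphorus ylide 28 (not isolated)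
Conditions: NaN(SiMe3)2 (1.0 equiv), THF, −78 °C; cannulated into 27 (3 equiv), THF, −78 °C → rt; then I2 (1 mol %), CH2Cl2, daylight, rt
Reagents that add atoms: none
Why: Wittig olefination of one formyl group of the dialdehyde used in excess (inverse addition limits double condensation); the semi‑stabilised ylide should give an E/Z mixture at the new bond, which iodine‑catalysed photoisomerisation equilibrates towards the all‑E isomer.

**Step 16**
Reactants: 29 (1R)-3,5,5-trimethyl-4-[(1E,3E,5E,7E,9E,11E)-3,7,12-trimethyl-13-oxotrideca-1,3,5,7,9,11-hexaen-1-yl]cyclohex-3-en-1-yl hexadecanoate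
Product: 30 (1R)-3,5,5-trimethyl-4-[(1E,3E,5E,7E,9E,11E,13E)-3,7,12-trimethyl-14-(4,4,5,5-tetramethyl-1,3,2-dioxaborolan-2-yl)tetradeca-1,3,5,7,9,11,13-heptaen-1-yl]cyclohex-3-en-1-yl hexadecanoate
Conditions: CrCl2 (8 equiv), Cl2CHBpin (2 equiv), LiI (4 equiv), THF, rt, dark
Reagents that add atoms: 2-(dichloromethyl)-4,4,5,5-tetramethyl-1,3,2-dioxaborolane, ClC(Cl)B1OC(C)(C)C(C)(C)O1
Why: Takai–Utimoto boryl olefination, in which the geminal dichromium reagent adds to the aldehyde and eliminates to the (E)‑alkenylboronate; divalent chromium should leave the ester alone.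

**Step 17**
Reactants: 14 (1R,4R)-4-[(1E,3E)-4-iodo-3-methylbuta-1,3-dien-1-yl]-3,5,5-trimethylcyclohex-2-en-1-ol; 30 (1R)-3,5,5-trimethyl-4-[(1E,3E,5E,7E,9E,11E,13E)-3,7,12-trimethyl-14-(4,4,5,5-tetramethyl-1,3,2-dioxaborolan-2-yl)tetradeca-1,3,5,7,9,11,13-heptaen-1-yl]cyclohex-3-en-1-yl hexadecanoate
Product: 31 (3R,3'R,6'R)-3'-hydroxy-β,ε-caroten-3-yl hexadecanoate
Conditions: Pd(PPh3)4 (10 mol %), 10% aq. TlOH (2.5 equiv), degassed THF, rt, dark; crystallisation
Reagents that add atoms: none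
Why: Suzuki–Miyaura coupling of an alkenyl iodide with an alkenylboronate at room temperature, stereoretentive at both partners; the free allylic alcohol and the ester should be tolerated, so no protecting group remains to be removed.

**Compound list**
1 | 2,4,4-trimethylcyclopentan-1-one | CC1CC(C)(C)CC1=O | starting material
2 | 2,4,4-trimethylcyclopent-2-en-1-one | CC1=CC(C)(C)CC1=O | intermediate
3 | 1,4-bis(trimethylsilyl)buta-1,3-diyne | C[Si](C)(C)C#CC#C[Si](C)(C)C | starting material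
4 | lithium 4-(trimethylsilyl)buta-1,3-diyn-1-ide (formed in the flask) | [Li]C#CC#C[Si](C)(C)C | intermediate
5 | buta-1,3-diyn-1-yl(trimethyl)silane | C#CC#C[Si](C)(C)C | intermediate
6 | chlorobis(cyclopentadienyl)[(1E)-4-(trimethylsilyl)but-1-en-3-yn-1-yl]zirconium (formed in the flask) | C[Si](C)(C)C#C/C=C/[Zr](Cl)(C1C=CC=C1)C1C=CC=C1 | intermediate
7 | trimethyl({(3R)-2,4,4-trimethyl-3-[(1E)-4-(trimethylsilyl)but-1-en-3-yn-1-yl]cyclopent-1-en-1-yl}oxy)silane | C[Si](C)(C)C#C/C=C/[C@H]1C(C)=C(O[Si](C)(C)C)CC1(C)C | intermediate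
8 | (2R)-1,3,3-trimethyl-2-[(1E)-4-(trimethylsilyl)but-1-en-3-yn-1-yl]-5-[(trimethylsilyl)oxy]bicyclo[3.1.0]hexane, cyclopropane CH2 anti to the alkenyl group | C[Si](C)(C)C#C/C=C/[C@H]1[C@]2(C)C[C@]2(O[Si](C)(C)C)CC1(C)C | intermediate
9 | (4R)-3-chloro-3,5,5-trimethyl-4-[(1E)-4-(trimethylsilyl)but-1-en-3-yn-1-yl]cyclohexan-1-one, both C-3 epimers (formed in the flask) | C[Si](C)(C)C#C/C=C/[C@H]1C(C)(Cl)CC(=O)CC1(C)C | intermediate
10 | (4R)-3,5,5-trimethyl-4-[(1E)-4-(trimethylsilyl)but-1-en-3-yn-1-yl]cyclohex-2-en-1-one | C[Si](C)(C)C#C/C=C/[C@H]1C(C)=CC(=O)CC1(C)C | intermediate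
11 | (1R,4R)-3,5,5-trimethyl-4-[(1E)-4-(trimethylsilyl)but-1-en-3-yn-1-yl]cyclohex-2-en-1-ol | C[Si](C)(C)C#C/C=C/[C@H]1C(C)=C[C@H](O)CC1(C)C | intermediate
12 | (1R,4R)-4-[(1E)-but-1-en-3-yn-1-yl]-3,5,5-trimethylcyclohex-2-en-1-ol | C#C/C=C/[C@H]1C(C)=C[C@H](O)CC1(C)C | intermediate
13 | dimethylaluminium alkoxide of (1R,4R)-4-[(1E,3E)-4-(dimethylalumanyl)-3-methylbuta-1,3-dien-1-yl]-3,5,5-trimethylcyclohex-2-en-1-ol (formed in the flask) | C[Al](C)/C=C(C)/C=C/[C@H]1C(C)=C[C@H](O[Al](C)C)CC1(C)C | intermediate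
14 | (1R,4R)-4-[(1E,3E)-4-iodo-3-methylbuta-1,3-dien-1-yl]-3,5,5-trimethylcyclohex-2-en-1-ol | I/C=C(C)/C=C/[C@H]1C(C)=C[C@H](O)CC1(C)C | intermediate
15 | (4R,6R)-4-hydroxy-2,2,6-trimethylcyclohexan-1-one (actinol) | O[C@@H]1C[C@@H](C)C(=O)C(C)(C)C1 | starting material
16 | (4R,6R)-4-[(tert-butyldimethylsilyl)oxy]-2,2,6-trimethylcyclohexan-1-one | CC(C)(C)[Si](C)(C)O[C@@H]1C[C@@H](C)C(=O)C(C)(C)C1 | intermediate
17 | lithium (4R)-4-[(tert-butyldimethylsilyl)oxy]-2,6,6-trimethylcyclohex-1-en-1-olate (formed in the flask) | CC(C)(C)[Si](C)(C)O[C@@H]1CC(C)=C(O[Li])C(C)(C)C1 | intermediate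
18 | (4R)-4-[(tert-butyldimethylsilyl)oxy]-2,6,6-trimethylcyclohex-1-en-1-yl trifluoromethanesulfonate | CC(C)(C)[Si](C)(C)O[C@@H]1CC(C)=C(OS(=O)(=O)C(F)(F)F)C(C)(C)C1 | intermediate
19 | (2E)-3-methylpent-2-en-4-yn-1-ol | OC/C=C(C)/C#C | starting material
20 | 2-{[(2E,4E)-3-methyl-5-(4,4,5,5-tetramethyl-1,3,2-dioxaborolan-2-yl)penta-2,4-dien-1-yl]oxy}-4,4,5,5-tetramethyl-1,3,2-dioxaborolane (formed in the flask) | CC1(C)OB(OC/C=C(C)/C=C/B2OC(C)(C)C(C)(C)O2)OC1(C)C | intermediate
21 | (2E,4E)-3-methyl-5-(4,4,5,5-tetramethyl-1,3,2-dioxaborolan-2-yl)penta-2,4-dien-1-ol | OC/C=C(C)/C=C/B1OC(C)(C)C(C)(C)O1 | intermediate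
22 | (2E,4E)-5-{(4R)-4-[(tert-butyldimethylsilyl)oxy]-2,6,6-trimethylcyclohex-1-en-1-yl}-3-methylpenta-2,4-dien-1-ol | CC(C)(C)[Si](C)(C)O[C@@H]1CC(C)=C(/C=C/C(C)=C/CO)C(C)(C)C1 | intermediate
23 | [(2E,4E)-5-{(4R)-4-[(tert-butyldimethylsilyl)oxy]-2,6,6-trimethylcyclohex-1-en-1-yl}-3-methylpenta-2,4-dien-1-yl](triphenyl)phosphonium bromide (formed in the flask) | [Br-].CC(C)(C)[Si](C)(C)O[C@@H]1CC(C)=C(/C=C/C(C)=C/C[P+](c2ccccc2)(c2ccccc2)c2ccccc2)C(C)(C)C1 | intermediate
24 | [(2E,4E)-5-[(4R)-4-hydroxy-2,6,6-trimethylcyclohex-1-en-1-yl]-3-methylpenta-2,4-dien-1-yl](triphenyl)phosphonium bromide | [Br-].O[C@@H]1CC(C)=C(/C=C/C(C)=C/C[P+](c2ccccc2)(c2ccccc2)c2ccccc2)C(C)(C)C1 | intermediate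
25 | hexadecanoyl chloride (palmitoyl chloride) | CCCCCCCCCCCCCCCC(Cl)=O | starting material
26 | [(2E,4E)-5-[(4R)-4-(hexadecanoyloxy)-2,6,6-trimethylcyclohex-1-en-1-yl]-3-methylpenta-2,4-dien-1-yl](triphenyl)phosphonium bromide | [Br-].CCCCCCCCCCCCCCCC(=O)O[C@@H]1CC(C)=C(/C=C/C(C)=C/C[P+](c2ccccc2)(c2ccccc2)c2ccccc2)C(C)(C)C1 | intermediate
27 | (2E,4E,6E)-2,7-dimethylocta-2,4,6-trienedial | O=C/C(C)=C/C=C/C=C(C)/C=O | starting material
28 | (1R)-3,5,5-trimethyl-4-[(1E,3E)-3-methyl-5-(triphenyl-λ5-phosphanylidene)penta-1,3-dien-1-yl]cyclohex-3-en-1-yl hexadecanoate (formed in the flask) | CCCCCCCCCCCCCCCC(=O)O[C@@H]1CC(C)=C(/C=C/C(C)=C/C=P(c2ccccc2)(c2ccccc2)c2ccccc2)C(C)(C)C1 | intermediate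
29 | (1R)-3,5,5-trimethyl-4-[(1E,3E,5E,7E,9E,11E)-3,7,12-trimethyl-13-oxotrideca-1,3,5,7,9,11-hexaen-1-yl]cyclohex-3-en-1-yl hexadecanoate | CCCCCCCCCCCCCCCC(=O)O[C@@H]1CC(C)=C(/C=C/C(C)=C/C=C/C(C)=C/C=C/C=C(C)/C=O)C(C)(C)C1 | intermediate
30 | (1R)-3,5,5-trimethyl-4-[(1E,3E,5E,7E,9E,11E,13E)-3,7,12-trimethyl-14-(4,4,5,5-tetramethyl-1,3,2-dioxaborolan-2-yl)tetradeca-1,3,5,7,9,11,13-heptaen-1-yl]cyclohex-3-en-1-yl hexadecanoate | CCCCCCCCCCCCCCCC(=O)O[C@@H]1CC(C)=C(/C=C/C(C)=C/C=C/C(C)=C/C=C/C=C(C)/C=C/B2OC(C)(C)C(C)(C)O2)C(C)(C)C1 | intermediate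
31 | (3R,3'R,6'R)-3'-hydroxy-β,ε-caroten-3-yl hexadecanoate (lutein 3-O-palmitate) | CCCCCCCCCCCCCCCC(=O)O[C@@H]1CC(C)=C(/C=C/C(C)=C/C=C/C(C)=C/C=C/C=C(C)/C=C/C=C(C)/C=C/[C@H]2C(C)=C[C@H](O)CC2(C)C)C(C)(C)C1 | target

**Step count and risks**
Total step count: 17. Longest linear sequence: 8 steps (steps 1, 3, 4, 5, 6, 7, 8, 17; the β‑branch 9, 10, 12, 13, 14, 15, 16, 17 is equally long).

Steps most likely to fail:

1. Step 3. The α‑methyl enone with a neopentyl β‑carbon may turn over slowly and the catalyst may discriminate the enone faces poorly. Fallback, setting out from 2 and 5 and returning at 12: the addition is run without chiral ligand (alkenylzirconocene 6, catalytic CuI·SMe2, TMSCl) to give the racemic silyl enol ether F1. This is taken through the conditions of steps 4 to 6 as the racemic siloxycyclopropane F2, the racemic chloroketone F3 (in the flask), the racemic enone F4 and the racemic trans‑alcohol F5. The enantiomers are then separated by lipase‑catalysed transesterification (Pseudomonas lipase, vinyl acetate, hexane), which should acetylate the (1R) alcohol to the (1R,4R)‑acetate F6 and leave the (1S,4S)‑alcohol F7. K2CO3 in MeOH cleaves the acetate and the alkynylsilane of F6 together and gives 12.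

2. Step 6. Hydride may be delivered with poor facial selectivity if the ring reacts through the conformer with a pseudo‑equatorial side chain. Fallback, setting out from 10 and returning at 12: the cis epimer, (1S,4R)‑alcohol F8, is made on purpose with a small hydride (NaBH4, CeCl3, MeOH, Luche conditions) or separated from the mixture. Its carbinol centre is inverted by a Mitsunobu reaction (4‑nitrobenzoic acid, PPh3, DIAD, THF) to the (1R,4R)‑4‑nitrobenzoate F9. K2CO3 in MeOH removes the ester and the alkynylsilane and gives 12.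

3. Step 17. The polyenylboronate may protodeboronate or the two labile polyene partners may decompose before transmetalation. Fallback, setting out from 29 and 12 and returning at 31: iodo‑olefination of aldehyde 29 (CHI3, CrCl2, THF, Takai olefination) gives the (E)‑polyenyl iodide F10. Enyne 12 is methylaluminated as in step 8 to the alane 13, which is coupled directly, without iodination, with F10 under Pd(PPh3)4 and ZnCl2 (Negishi alkenyl–alkenyl coupling) to give 31.

**Further compounds**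
F1 | step 3 | racemic trimethyl({2,4,4-trimethyl-3-[(1E)-4-(trimethylsilyl)but-1-en-3-yn-1-yl]cyclopent-1-en-1-yl}oxy)silane | C[Si](C)(C)C#C/C=C/C1C(C)=C(O[Si](C)(C)C)CC1(C)C
F2 | step 3 | racemic 1,3,3-trimethyl-2-[(1E)-4-(trimethylsilyl)but-1-en-3-yn-1-yl]-5-[(trimethylsilyl)oxy]bicyclo[3.1.0]hexane | C[Si](C)(C)C#C/C=C/C1C2(C)CC2(O[Si](C)(C)C)CC1(C)C
F3 | step 3 | racemic 3-chloro-3,5,5-trimethyl-4-[(1E)-4-(trimethylsilyl)but-1-en-3-yn-1-yl]cyclohexan-1-one | C[Si](C)(C)C#C/C=C/C1C(C)(Cl)CC(=O)CC1(C)C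
F4 | step 3 | racemic 3,5,5-trimethyl-4-[(1E)-4-(trimethylsilyl)but-1-en-3-yn-1-yl]cyclohex-2-en-1-one | C[Si](C)(C)C#C/C=C/C1C(C)=CC(=O)CC1(C)C
F5 | step 3 | racemic trans-3,5,5-trimethyl-4-[(1E)-4-(trimethylsilyl)but-1-en-3-yn-1-yl]cyclohex-2-en-1-ol | C[Si](C)(C)C#C/C=C/[C@H]1C(C)=C[C@H](O)CC1(C)C.C[Si](C)(C)C#C/C=C/[C@@H]1C(C)=C[C@@H](O)CC1(C)C
F6 | step 3 | (1R,4R)-3,5,5-trimethyl-4-[(1E)-4-(trimethylsilyl)but-1-en-3-yn-1-yl]cyclohex-2-en-1-yl acetate | C[Si](C)(C)C#C/C=C/[C@H]1C(C)=C[C@H](OC(C)=O)CC1(C)C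
F7 | step 3 | (1S,4S)-3,5,5-trimethyl-4-[(1E)-4-(trimethylsilyl)but-1-en-3-yn-1-yl]cyclohex-2-en-1-ol | C[Si](C)(C)C#C/C=C/[C@@H]1C(C)=C[C@@H](O)CC1(C)C
F8 | step 6 | (1S,4R)-3,5,5-trimethyl-4-[(1E)-4-(trimethylsilyl)but-1-en-3-yn-1-yl]cyclohex-2-en-1-ol | C[Si](C)(C)C#C/C=C/[C@H]1C(C)=C[C@@H](O)CC1(C)C
F9 | step 6 | (1R,4R)-3,5,5-trimethyl-4-[(1E)-4-(trimethylsilyl)but-1-en-3-yn-1-yl]cyclohex-2-en-1-yl 4-nitrobenzoate | C[Si](C)(C)C#C/C=C/[C@H]1C(C)=C[C@H](OC(=O)c2ccc(cc2)[N+](=O)[O-])CC1(C)C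
F10 | step 17 | (1R)-4-[(1E,3E,5E,7E,9E,11E,13E)-14-iodo-3,7,12-trimethyltetradeca-1,3,5,7,9,11,13-heptaen-1-yl]-3,5,5-trimethylcyclohex-3-en-1-yl hexadecanoate | CCCCCCCCCCCCCCCC(=O)O[C@@H]1CC(C)=C(/C=C/C(C)=C/C=C/C(C)=C/C=C/C=C(C)/C=C/I)C(C)(C)C1
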